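**Strategy**

Isoflavene numbering is used (O1, C2, C3, C4, ring A C4a–C8a, ring B C1'–C6'). The target is read as a ring-opened cis-pterocarpan: the C2' oxygen of ring B can reach C4, a benzylic carbon whose cation is stabilised by O1 and the C5 methoxy (ortho) and the C7 methoxy (para) of ring A. One Heck-type oxyarylation joins 5,7-dimethoxy-6-prenyl-2H-chromene, unsubstituted at C3, and a 2-iodophenol silylated para to iodine, forming C3–C1', C4–O2' and the dihydrofuran ring together. A silyl triflate then breaks the same C4–O bond with loss of H3, and fluoride frees both phenols.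

Key step: step 6

Remark: the target has no stereocentre, so the pterocarpan is carried as the racemate (one enantiomer drawn) and its two stereocentres disappear in the ring opening; 4-iodoresorcinol is taken as a purchasable starting material, and prenyl means 3-methylbut-2-enyl.

**Route**

Step 1
Reactants: 1 3,5-dimethoxyphenol
Product: 2 (3,5-dimethoxyphenoxy)triisopropylsilane
Conditions: TIPSCl, imidazole, DMF, rt
Reagents that add atoms: chlorotriisopropylsilane (TIPSCl), CC(C)[Si](Cl)(C(C)C)C(C)C
Why: Silylation of a phenol with a silyl chloride and imidazole should proceed cleanly, and the bulky, poorly coordinating OTIPS group is chosen so that C2 and C6 are shielded from butyllithium in step 2.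

Step 2
Reactants: 2 (3,5-dimethoxyphenoxy)triisopropylsilane; 3 prenyl bromide (1-bromo-3-methylbut-2-ene)
Product: 5 (3,5-dimethoxy-4-prenylphenoxy)triisopropylsilane, via the aryllithium 4 (not isolated)
Conditions: n-BuLi, THF, 0 °C to rt; then 3, −78 °C to rt
Reagents that add atoms: none
Why: Directed ortho-metalation should occur at C4, the only carbon flanked by two lithium-coordinating methoxy groups, and the aryllithium is then alkylated at the primary carbon of the allylic bromide (SN2).

Step 3
Reactants: 5 (3,5-dimethoxy-4-prenylphenoxy)triisopropylsilane; 6 propargyl bromide (3-bromoprop-1-yne)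
Product: 8 1,3-dimethoxy-2-prenyl-5-(prop-2-ynyloxy)benzene, via the ammonium phenoxide 7 (not isolated)
Conditions: TBAF, THF, 0 °C; then 6, rt
Reagents that add atoms: none
Why: Fluoride cleaves the aryl silyl ether and the resulting tetrabutylammonium phenoxide should be O-alkylated in the same flask by the reactive propargylic bromide (Williamson ether synthesis).

Step 4
Reactants: 8 1,3-dimethoxy-2-prenyl-5-(prop-2-ynyloxy)benzene
Product: 10 5,7-dimethoxy-6-prenyl-2H-chromene, via the 2-allenylphenol 9 (not isolated)
Conditions: PhNEt2, 200 °C
Reagents that add atoms: none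
Why: Aryl propargyl ether Claisen rearrangement, in which a [3,3] shift to either of the two equivalent ortho carbons gives the allenylphenol and a 1,5-hydrogen shift followed by oxa-6π electrocyclisation closes the pyran, so the symmetry of the ether allows only one chromene.

Step 5
Reactants: 11 4-iodoresorcinol (4-iodobenzene-1,3-diol)
Product: 12 2-iodo-5-(triisopropylsilyloxy)phenol
Conditions: TIPSCl (1.0 equiv), imidazole, CH2Cl2, −20 to 0 °C
Reagents that add atoms: chlorotriisopropylsilane (TIPSCl), CC(C)[Si](Cl)(C(C)C)C(C)C
Why: Sterically controlled monosilylation, in which the hydroxyl ortho to iodine is shielded by the halogen so the bulky silyl chloride should react at the hydroxyl para to iodine, and the TIPS group is preferred to a smaller silyl group for this selectivity and for its stability to carbonate in step 6.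

Step 6
Reactants: 10 5,7-dimethoxy-6-prenyl-2H-chromene; 12 2-iodo-5-(triisopropylsilyloxy)phenol
Product: 13 rac-(6aR,11aR)-1,3-dimethoxy-2-prenyl-9-(triisopropylsilyloxy)pterocarpan (cis-6a,11a-dihydro-6H-benzofuro[3,2-c]chromene core)
Conditions: Pd(OAc)2 (10 mol%), Ag2CO3 (3 equiv), acetone, reflux
Reagents that add atoms: none
Why: Pd(OAc)2 is reduced in the flask to zerovalent palladium, which inserts into the C–I bond of 12; Ag2CO3 removes iodide and the phenolic proton, and the cationic arylpalladium species adds syn across C3=C4 of 10, aryl to C3 and palladium to benzylic C4. No syn β-hydrogen is available (H3 is anti to palladium and C4a is aromatic), so the palladium-bound phenoxide forms the C4–O2' bond by C–O reductive elimination from a six-membered oxapalladacycle, formally a 5-exo-tet closure of the dihydrofuran with retention at C4, and zerovalent palladium is returned. The closest known reaction type is the Heck-type oxyarylation of 2H-chromenes with 2-iodophenols to pterocarpans. The two new stereocentres, C3 and C4 (C6a and C11a of the pterocarpan), are set together by the syn addition and the retentive C–O bond formation, so only the cis ring fusion can form and the product is racemic. Regioselectivity requires palladium, and hence oxygen, on C4, which is secured by O1 and the C5 and C7 methoxy groups that make C4 the carbon best able to hold the metal as a stabilised benzyl unit. Chemoselectivity for the chromene alkene over the prenyl alkene follows from the strained cis-disubstituted styrene inserting far faster than a hindered trisubstituted alkene.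

Step 7
Reactants: 13 rac-(6aR,11aR)-1,3-dimethoxy-2-prenyl-9-(triisopropylsilyloxy)pterocarpan
Product: 14 3-[2-(tert-butyldimethylsilyloxy)-4-(triisopropylsilyloxy)phenyl]-5,7-dimethoxy-6-prenyl-2H-chromene
Conditions: TBSOTf, Et3N, CH2Cl2, −78 to 0 °C
Reagents that add atoms: tert-butyldimethylsilyl trifluoromethanesulfonate (TBSOTf), CC(C)(C)[Si](C)(C)OS(=O)(=O)C(F)(F)F
Why: Proposed new method: TBSOTf should silylate the dihydrofuran oxygen O2', the silyloxonium ion should ionise at C4 because the cation is benzylic to ring A and stabilised by O1, the C5 methoxy and the C7 methoxy, Et3N then removes H3 (E1) to give the conjugated C3=C4 alkene, and the new aryl silyl ether cannot add back, so the opening is irreversible and both stereocentres are erased; the closest known reaction types are the eliminative opening of epoxides and acetals by a silyl triflate and an amine and the acid ionisation of the benzylic C–O bond of pterocarpans.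

Step 8
Reactants: 14 3-[2-(tert-butyldimethylsilyloxy)-4-(triisopropylsilyloxy)phenyl]-5,7-dimethoxy-6-prenyl-2H-chromene
Product: 15 dehydroglyasperin D, 4-(5,7-dimethoxy-6-prenyl-2H-chromen-3-yl)benzene-1,3-diol
Conditions: TBAF, AcOH, THF, 0 °C to rt
Reagents that add atoms: none
Why: Fluoride-mediated cleavage of both aryl silyl ethers, buffered with acetic acid so that the electron-rich phenoxides are not left in base while no acid strong enough to protonate C3 and re-close the furan ring is present.

**Compound list**

1 | 3,5-dimethoxyphenol | COc1cc(O)cc(OC)c1 | starting material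
2 | (3,5-dimethoxyphenoxy)triisopropylsilane | COc1cc(O[Si](C(C)C)(C(C)C)C(C)C)cc(OC)c1 | intermediate
3 | prenyl bromide (1-bromo-3-methylbut-2-ene) | CC(C)=CCBr | starting material
4 | [2,6-dimethoxy-4-(triisopropylsilyloxy)phenyl]lithium | [Li]c1c(OC)cc(O[Si](C(C)C)(C(C)C)C(C)C)cc1OC | intermediate (not isolated)
5 | (3,5-dimethoxy-4-prenylphenoxy)triisopropylsilane | COc1cc(O[Si](C(C)C)(C(C)C)C(C)C)cc(OC)c1CC=C(C)C | intermediate
6 | propargyl bromide (3-bromoprop-1-yne) | C#CCBr | starting material
7 | tetrabutylammonium 3,5-dimethoxy-4-prenylphenoxide | CCCC[N+](CCCC)(CCCC)CCCC.COc1cc([O-])cc(OC)c1CC=C(C)C | intermediate (not isolated)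
8 | 1,3-dimethoxy-2-prenyl-5-(prop-2-ynyloxy)benzene | C#CCOc1cc(OC)c(CC=C(C)C)c(OC)c1 | intermediate
9 | 3,5-dimethoxy-4-prenyl-2-(propa-1,2-dienyl)phenol | C=C=Cc1c(O)cc(OC)c(CC=C(C)C)c1OC | intermediate (not isolated)
10 | 5,7-dimethoxy-6-prenyl-2H-chromene | COc1cc2c(c(OC)c1CC=C(C)C)C=CCO2 | intermediate
11 | 4-iodoresorcinol (4-iodobenzene-1,3-diol) | Oc1ccc(I)c(O)c1 | starting material
12 | 2-iodo-5-(triisopropylsilyloxy)phenol | Oc1cc(O[Si](C(C)C)(C(C)C)C(C)C)ccc1I | intermediate
13 | rac-(6aR,11aR)-1,3-dimethoxy-2-prenyl-9-(triisopropylsilyloxy)pterocarpan, cis-fused, one enantiomer drawn | COc1cc2c(c(OC)c1CC=C(C)C)[C@@H]1Oc3cc(O[Si](C(C)C)(C(C)C)C(C)C)ccc3[C@@H]1CO2 | intermediate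
14 | 3-[2-(tert-butyldimethylsilyloxy)-4-(triisopropylsilyloxy)phenyl]-5,7-dimethoxy-6-prenyl-2H-chromene | COc1cc2c(c(OC)c1CC=C(C)C)C=C(c1ccc(O[Si](C(C)C)(C(C)C)C(C)C)cc1O[Si](C)(C)C(C)(C)C)CO2 | intermediate
15 | dehydroglyasperin D | COc1cc2c(c(OC)c1CC=C(C)C)C=C(c1ccc(O)cc1O)CO2 | target

**Step count and risks**

Total step count: 8. Longest linear sequence: 7 (steps 1 to 4, then 6 to 8).

Steps most likely to fail:

1. Step 7. The amine-complexed silyl triflate may be too weak a Lewis acid to ionise the C4–O2' bond. Alternatively, the C4 cation may be captured by the electron-rich C8 of a second molecule faster than it loses H3, giving oligomers.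
   Fallback, from 13 back to 15, using known reaction types (Lewis acid thiolysis of an activated benzyl aryl ether, sulfide oxidation, sulfoxide syn elimination). Thiophenol with BF3·OEt2 in CH2Cl2 at −78 °C should intercept the same cation at sulfur, anti to the C3 aryl group, to give the trans-4-(phenylthio)isoflavan-2'-ol F1. One equivalent of mCPBA at −78 °C should give the sulfoxide F2. Heating F2 in toluene over NaHCO3 (H3 is cis to sulfur) should give the 4'-O-silyl isoflav-3-ene F3. The conditions of step 8 then remove the remaining silyl group and give 15.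

2. Step 6. Oxidative addition into the electron-rich iodophenol may be slow, leading to precipitation of palladium metal. The sensitive benzylic ether of the product may also ionise under the silver salt at reflux.
   Fallback, from 12 and 10 back to 13, by the stoichiometric arylmercury version of the oxyarylation. Iodine–lithium exchange on 12 (n-BuLi, 2.1 equiv, THF, −78 °C) should give the dilithio phenoxide F4. Quenching F4 with HgCl2 should give, after work-up, the arylmercury chloride F5. F5 with 10 and one equivalent of Li2PdCl4 in acetone at rt transfers the aryl group to divalent palladium without heat or silver, and the same syn insertion and ring closure should deliver 13.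

3. Step 5. Discrimination between the two hydroxyls may be incomplete, with silylation at the hydroxyl ortho to iodine and double silylation consuming material.
   Fallback, from 11 and 10 back to 13, by protecting after the annulation instead of before it. Oxyarylation of 10 with unprotected 11 under the conditions of step 6 should give the free phenol pterocarpan F6, because only the hydroxyl ortho to iodine can close the ring. Silylation of its single hydroxyl (TIPSCl, imidazole, DMF) then gives 13 with no selectivity question.

Further compounds
F1 | step 7 | trans-2-[5,7-dimethoxy-4-(phenylthio)-6-prenylchroman-3-yl]-5-(triisopropylsilyloxy)phenol, racemic, one enantiomer drawn | COc1cc2c(c(OC)c1CC=C(C)C)[C@@H](Sc1ccccc1)[C@H](c1ccc(O[Si](C(C)C)(C(C)C)C(C)C)cc1O)CO2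
F2 | step 7 | trans-2-[5,7-dimethoxy-4-(phenylsulfinyl)-6-prenylchroman-3-yl]-5-(triisopropylsilyloxy)phenol, racemic, mixture at sulfur | COc1cc2c(c(OC)c1CC=C(C)C)[C@@H](S(=O)c1ccccc1)[C@H](c1ccc(O[Si](C(C)C)(C(C)C)C(C)C)cc1O)CO2
F3 | step 7 | 2-(5,7-dimethoxy-6-prenyl-2H-chromen-3-yl)-5-(triisopropylsilyloxy)phenol | COc1cc2c(c(OC)c1CC=C(C)C)C=C(c1ccc(O[Si](C(C)C)(C(C)C)C(C)C)cc1O)CO2
F4 | step 6 | lithium 2-lithio-5-(triisopropylsilyloxy)phenoxide | [Li]Oc1cc(O[Si](C(C)C)(C(C)C)C(C)C)ccc1[Li]
F5 | step 6 | 2-(chloromercurio)-5-(triisopropylsilyloxy)phenol | Oc1cc(O[Si](C(C)C)(C(C)C)C(C)C)ccc1[Hg]Cl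
F6 | step 5 | rac-(6aR,11aR)-9-hydroxy-1,3-dimethoxy-2-prenylpterocarpan, cis-fused, one enantiomer drawn | COc1cc2c(c(OC)c1CC=C(C)C)[C@@H]1Oc3cc(O)ccc3[C@@H]1CO2
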